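**Plan**

1. Numbering (eremophilane): ring A = C1–C5 + C10, ring B = C5–C10; C11 (on C7) bears C12H2OH and C13H3; C14 and C15 are the methyls on C5 and C4; β is the face of C14.
2. Retrosynthesis: cut the C3–O ester bond (acid 34, attached last with inversion), remove the C9 hydroxyl, then cut C3–C4 and C5–C10 together; the open chain is cut at C8–C9 (acyl chloride + butenyl Grignard), C6–C7 (β-keto ester alkylation) and C1=C2 (cross-metathesis).
3. Enabling feature: the C3 oxygen sits 1,2 to C4, and C4/C5 carry cis methyls, so ring A (with a C1=C2 bond and C15 raised to CHO) is the ortho/endo Diels–Alder adduct of the 1-silyloxydiene C3=C2–C1=C10 with the (E)-enal C4=C5; the chain C6–C7(=C11)–C8–C9 that becomes ring B is the tether.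
4. Forward: the acyclic chain is built with the tetrasubstituted C7=C11 alkene fixed (Z enol triflate, then methyl cuprate); rings A and B close together in step 13; C15 is reduced back to CH3, C1=C2 hydrogenated, C8 oxidised, the ester attached and C9 hydroxylated.
5. Stereochemistry: only C8 is set by a reagent (CBS reduction); its axial silyl ether (A(1,3) strain with C13) relays to C3, C4, C5 and C10 through the E,E-diene/E-enal/endo transition state, and C8 is then erased as the ketone.
6. C3 is inverted to 3α in the Mitsunobu esterification; the 9α-OH enters the C8 enolate anti to the axial C14.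

Key step: step 13

Remark on the chemistry (assumption): ethyl (E)-4-bromo-3-methylbut-2-enoate (6) is used as the pure E isomer, bought as such or separated from the commercial E/Z mixture by chromatography.

**Route**

Step 1
Reactants: 1 methyl 4-chloro-3-oxobutanoate; 2 4-methoxybenzyl alcohol
Product: 3 methyl 4-[(4-methoxybenzyl)oxy]-3-oxobutanoate
Conditions: NaH (2.2 equiv), THF, 0 → 23 °C; aq. NH4Cl
Reagents that add atoms: none
Why: Williamson-type SN2 displacement of the chloride by the benzylic alkoxide while the β-keto ester is masked as its sodium enolate (hence two equivalents of base), the standard access to 4-alkoxyacetoacetates.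

Step 2
Reactants: 3 methyl 4-[(4-methoxybenzyl)oxy]-3-oxobutanoate; 4 2-(trimethylsilyl)ethanol
Product: 5 2-(trimethylsilyl)ethyl 4-[(4-methoxybenzyl)oxy]-3-oxobutanoate
Conditions: DMAP (0.3 equiv), toluene, 110 °C, 4 Å molecular sieves
Reagents that add atoms: none
Why: DMAP-catalysed transesterification of a β-keto ester (through the acylketene) installs a fluoride-cleavable ester, so that C8 can later be told apart from the C15 ethyl ester.

Step 3
Reactants: 5 2-(trimethylsilyl)ethyl 4-[(4-methoxybenzyl)oxy]-3-oxobutanoate; 6 ethyl (E)-4-bromo-3-methylbut-2-enoate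
Product: 7 1-ethyl 6-[2-(trimethylsilyl)ethyl] (2E)-5-{[(4-methoxybenzyl)oxy]acetyl}-3-methylhex-2-enedioate (racemic at the future C7)
Conditions: NaH (1.05 equiv), THF, 0 °C; then 6, 0 → 23 °C
Reagents that add atoms: none
Why: SN2 C-alkylation of the stabilised β-keto ester enolate by the primary allylic bromide forms the C6–C7 bond; the β,β-disubstituted enoate resists conjugate addition and keeps its E geometry, and the new centre is erased in step 4.

Step 4
Reactants: 7 1-ethyl 6-[2-(trimethylsilyl)ethyl] (2E)-5-{[(4-methoxybenzyl)oxy]acetyl}-3-methylhex-2-enedioate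
Product: 8 1-ethyl 6-[2-(trimethylsilyl)ethyl] (2E,5Z)-5-{2-[(4-methoxybenzyl)oxy]-1-(trifluoromethylsulfonyloxy)ethylidene}-3-methylhex-2-enedioate
Conditions: NaH (1.1 equiv), Et2O, 0 °C; then Tf2O, −78 → 0 °C
Reagents that add atoms: trifluoromethanesulfonic anhydride (O=S(=O)(OS(=O)(=O)C(F)(F)F)C(F)(F)F)
Why: O-sulfonylation of the sodium enolate, in which Na+ holds the enolate oxygen and the ester carbonyl cis, should give the Z enol triflate (OTf cis to C8, CH2OPMB cis to C6).

Step 5
Reactants: 8 1-ethyl 6-[2-(trimethylsilyl)ethyl] (2E,5Z)-5-{2-[(4-methoxybenzyl)oxy]-1-(trifluoromethylsulfonyloxy)ethylidene}-3-methylhex-2-enedioate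
Product: 9 1-ethyl 6-[2-(trimethylsilyl)ethyl] (2E,5E)-5-{1-[(4-methoxybenzyl)oxy]propan-2-ylidene}-3-methylhex-2-enedioate
Conditions: Me2CuLi (from CuI and 2 MeLi), Et2O, −78 → −20 °C
Reagents that add atoms: lithium dimethylcuprate ([Li+].C[Cu-]C)
Why: Enol triflate–organocuprate coupling (addition–elimination on the β-triflyloxy acrylate) replaces OTf by CH3 with retention, which fixes C7=C11 with C13 cis to C8 and C12 cis to C6; the β,β-disubstituted C15 enoate is inert at this temperature.

Step 6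
Reactants: 9 1-ethyl 6-[2-(trimethylsilyl)ethyl] (2E,5E)-5-{1-[(4-methoxybenzyl)oxy]propan-2-ylidene}-3-methylhex-2-enedioate
Product: 10 (2E,4E)-6-ethoxy-2-{1-[(4-methoxybenzyl)oxy]propan-2-ylidene}-4-methyl-6-oxohex-4-enoic acid
Conditions: Bu4NF, THF, 0 → 23 °C; dilute aq. HCl work-up
Reagents that add atoms: none
Why: Fluoride attacks silicon and the 2-silylethyl ester fragments to the carboxylate (β-elimination), leaving the ethyl ester and the PMB ether untouched.

Step 7
Reactants: 10 (2E,4E)-6-ethoxy-2-{1-[(4-methoxybenzyl)oxy]propan-2-ylidene}-4-methyl-6-oxohex-4-enoic acid; 11 but-3-en-1-ylmagnesium bromide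
Product: 13 ethyl (2E,5E)-5-{1-[(4-methoxybenzyl)oxy]propan-2-ylidene}-3-methyl-6-oxodeca-2,9-dienoate, via acid chloride 12 (not isolated)
Conditions: 1-chloro-N,N,2-trimethylprop-1-en-1-amine, CH2Cl2, 0 → 23 °C; evaporate; then 11 (1.1 equiv), Fe(acac)3 (3 mol%), THF, −78 °C
Reagents that add atoms: none
Why: Neutral conversion of the acid into its chloride, then iron-catalysed acylation of the Grignard reagent (ketone synthesis from acid chlorides), which is much faster than attack on the ethyl ester and stops at the ketone; this forms C8–C9.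

Step 8
Reactants: 13 ethyl (2E,5E)-5-{1-[(4-methoxybenzyl)oxy]propan-2-ylidene}-3-methyl-6-oxodeca-2,9-dienoate
Product: 14 ethyl (2E,5E,6S)-6-hydroxy-5-{1-[(4-methoxybenzyl)oxy]propan-2-ylidene}-3-methyldeca-2,9-dienoate (C8 is S)
Conditions: (R)-2-methyl-CBS-oxazaborolidine (20 mol%), catecholborane (1.5 equiv), toluene, −78 °C; aq. NaOH work-up
Reagents that add atoms: none
Why: Corey–Bakshi–Shibata reduction: the oxazaborolidine binds the ketone anti to the bulky tetrasubstituted alkenyl group and delivers hydride to one face, which should set C8 as S; catecholborane does not hydroborate the terminal alkene at −78 °C.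

Step 9
Reactants: 14 ethyl (2E,5E,6S)-6-hydroxy-5-{1-[(4-methoxybenzyl)oxy]propan-2-ylidene}-3-methyldeca-2,9-dienoate; 15 (E)-but-2-enal
Product: 16 ethyl (2E,5E,6S,9E)-6-hydroxy-5-{1-[(4-methoxybenzyl)oxy]propan-2-ylidene}-3-methyl-11-oxoundeca-2,9-dienoate
Conditions: second-generation Grubbs catalyst (5 mol%), 15 (5 equiv), CH2Cl2, 40 °C
Reagents that add atoms: none
Why: Olefin cross-metathesis of the monosubstituted alkene with excess crotonaldehyde should give the E enal (C1=C2–C3HO); the tri- and tetrasubstituted alkenes do not take part.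

Step 10
Reactants: 16 ethyl (2E,5E,6S,9E)-6-hydroxy-5-{1-[(4-methoxybenzyl)oxy]propan-2-ylidene}-3-methyl-11-oxoundeca-2,9-dienoate
Product: 18 ethyl (2E,5E,6S,8E,10E)-11-[(tert-butyldimethylsilyl)oxy]-5-{1-[(4-methoxybenzyl)oxy]propan-2-ylidene}-3-methyl-6-[(triethylsilyl)oxy]undeca-2,8,10-trienoate, via triethylsilyl ether enal 17 (not isolated)
Conditions: Et3SiOTf (1.1 equiv), 2,6-lutidine, CH2Cl2, −78 °C; then Et3N (3 equiv), t-BuMe2SiOTf (1.3 equiv), −78 → 0 °C
Reagents that add atoms: triethylsilyl triflate (CC[Si](CC)(CC)OS(=O)(=O)C(F)(F)F); tert-butyldimethylsilyl triflate (CC(C)(C)[Si](C)(C)OS(=O)(=O)C(F)(F)F)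
Why: Silylation of the C8 alcohol with the weak base, then soft enolisation of the enal (O-silylation and γ-deprotonation at C10 by Et3N), gives the 1-silyloxydiene; the s-trans enal leads to the E enol ether and the new C10=C1 bond should form mainly E.

Step 11
Reactants: 18 ethyl (2E,5E,6S,8E,10E)-11-[(tert-butyldimethylsilyl)oxy]-5-{1-[(4-methoxybenzyl)oxy]propan-2-ylidene}-3-methyl-6-[(triethylsilyl)oxy]undeca-2,8,10-trienoate
Product: 19 (2E,5E,6S,8E,10E)-11-[(tert-butyldimethylsilyl)oxy]-5-{1-[(4-methoxybenzyl)oxy]propan-2-ylidene}-3-methyl-6-[(triethylsilyl)oxy]undeca-2,8,10-trien-1-ol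
Conditions: i-Bu2AlH (2.5 equiv), CH2Cl2, −78 °C
Reagents that add atoms: none
Why: 1,2-Reduction of the α,β-unsaturated ester to the allylic alcohol; silyl ethers, the silyl dienol ether and the PMB ether are inert to the hydride at low temperature.

Step 12
Reactants: 19 (2E,5E,6S,8E,10E)-11-[(tert-butyldimethylsilyl)oxy]-5-{1-[(4-methoxybenzyl)oxy]propan-2-ylidene}-3-methyl-6-[(triethylsilyl)oxy]undeca-2,8,10-trien-1-ol
Product: 20 (2E,5E,6S,8E,10E)-11-[(tert-butyldimethylsilyl)oxy]-5-{1-[(4-methoxybenzyl)oxy]propan-2-ylidene}-3-methyl-6-[(triethylsilyl)oxy]undeca-2,8,10-trienal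
Conditions: MnO2 (20 equiv), CH2Cl2, 23 °C; filtration, used at once
Reagents that add atoms: none
Why: Allylic oxidation of the primary alcohol on MnO2 under neutral conditions raises C15 to the aldehyde that activates the dienophile, with the E geometry kept and the silyl dienol ether spared.

Step 13
Reactants: 20 (2E,5E,6S,8E,10E)-11-[(tert-butyldimethylsilyl)oxy]-5-{1-[(4-methoxybenzyl)oxy]propan-2-ylidene}-3-methyl-6-[(triethylsilyl)oxy]undeca-2,8,10-trienal
Product: 21 3β-[(tert-butyldimethylsilyl)oxy]-12-[(4-methoxybenzyl)oxy]-8α-[(triethylsilyl)oxy]eremophila-1,7(11)E-dien-15-al (4β-CHO, 5β-CH3, 10α-H, trans-fused)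
Conditions: Me2AlCl (1.2 equiv), CH2Cl2, −78 → −30 °C; Et3N, then aq. NaHCO3
Reagents that add atoms: none
Why: Me2AlCl binds the aldehyde oxygen of the s-trans enal and lowers its LUMO, and the electron-rich 1-silyloxydiene C3=C2–C1=C10 adds across C4=C5 in a concerted but asynchronous [4+2] in which the C10–C5 bond (nucleophilic diene terminus to the enal β-carbon) leads and C3–C4 follows, the polarity of a Mukaiyama–Michael/aldol sequence. The closest known reaction type is the Lewis-acid-promoted type 1 intramolecular Diels–Alder reaction of (E,E)-1,3,9-decatrienes with an aldehyde-activated terminal dienophile, together with the ortho/endo cycloaddition of 1-silyloxybutadienes with enals. Ring A closes as the six-membered [4+2] adduct, and ring B closes in the same event through the four-atom tether C6–C7–C8–C9 in a chair-like six-membered transition state with the tether anti to the diene, hence the trans ring fusion. The cis relation of C15 and C14 follows from the E geometry of the enal, the cis relation of the C3 oxygen and C9 from the E,E geometry of the diene, and the endo position of the aluminium-bound CHO under the diene makes C3–O and C15 cis and puts C14 and H10 trans. The absolute sense comes from C8: its C–H must eclipse the C7=C11 plane to avoid A(1,3) strain with C13, so the OSiEt3 group is axial on the forming ring B and only one of the two chair-like transition states is free of this strain. The step needs endo and π-facial selectivity; the first is secured by the Lewis acid and the E enal (CHO trans to the tether), the second by the allylic-strain lock at C8.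

Step 14
Reactants: 21 3β-[(tert-butyldimethylsilyl)oxy]-12-[(4-methoxybenzyl)oxy]-8α-[(triethylsilyl)oxy]eremophila-1,7(11)E-dien-15-al
Product: 23 3β-[(tert-butyldimethylsilyl)oxy]-12-[(4-methoxybenzyl)oxy]eremophila-1,7(11)E-diene-8α,15-diol, via triethylsilyl ether alcohol 22 (not isolated)
Conditions: NaBH4, MeOH/CH2Cl2, −20 °C; then AcOH to pH 6, PPTS, 23 °C
Reagents that add atoms: none
Why: Borohydride reduction removes at once the β-silyloxy aldehyde that could eliminate the C3 oxygen, and mild acid methanolysis then cleaves the triethylsilyl ether selectively (the hindered secondary TBS ether and the PMB ether survive).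

Step 15
Reactants: 23 3β-[(tert-butyldimethylsilyl)oxy]-12-[(4-methoxybenzyl)oxy]eremophila-1,7(11)E-diene-8α,15-diol
Product: 25 3β-[(tert-butyldimethylsilyl)oxy]-12-[(4-methoxybenzyl)oxy]eremophila-1,7(11)E-dien-8α-ol, via mesylate 24 (not isolated)
Conditions: MsCl (1.05 equiv), Et3N, CH2Cl2, −40 °C; then LiEt3BH (5 equiv), THF, 0 → 50 °C
Reagents that add atoms: none
Why: Selective sulfonylation of the primary alcohol over the hindered axial C8 alcohol, then SN2 displacement by hydride, returns C15 to the C4 methyl group without touching C4.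

Step 16
Reactants: 25 3β-[(tert-butyldimethylsilyl)oxy]-12-[(4-methoxybenzyl)oxy]eremophila-1,7(11)E-dien-8α-ol
Product: 26 3β-[(tert-butyldimethylsilyl)oxy]-12-[(4-methoxybenzyl)oxy]eremophil-7(11)E-en-8α-ol
Conditions: H2 (4 atm), RhCl(PPh3)3 (10 mol%), benzene/EtOH, 23 °C
Reagents that add atoms: none
Why: Homogeneous hydrogenation reduces the cis-disubstituted C1=C2 alkene and leaves the tetrasubstituted C7=C11 alkene and the benzylic ether alone.

Step 17
Reactants: 26 3β-[(tert-butyldimethylsilyl)oxy]-12-[(4-methoxybenzyl)oxy]eremophil-7(11)E-en-8α-ol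
Product: 27 3β-[(tert-butyldimethylsilyl)oxy]-12-[(4-methoxybenzyl)oxy]eremophil-7(11)E-en-8-one
Conditions: Dess–Martin periodinane, NaHCO3, CH2Cl2, 0 → 23 °C
Reagents that add atoms: none
Why: Oxidation of the only free alcohol gives the C8 ketone conjugated with C7=C11 and erases the helper stereocentre; the periodinane needs no alignment of the in-plane C8–H with the π bond, and the buffer prevents acid-induced alkene migration.

Step 18
Reactants: 27 3β-[(tert-butyldimethylsilyl)oxy]-12-[(4-methoxybenzyl)oxy]eremophil-7(11)E-en-8-one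
Product: 28 3β-hydroxy-12-[(4-methoxybenzyl)oxy]eremophil-7(11)E-en-8-one (axial 3β-OH)
Conditions: HF·pyridine, pyridine, THF, 0 → 40 °C
Reagents that add atoms: none
Why: Fluoride cleavage of the hindered secondary silyl ether under mildly acidic conditions, which avoid base-induced dienolisation (and E/Z scrambling) of the enone.

Step 19
Reactants: 29 (E)-oct-2-enal
Product: 30 (E)-non-3-en-1-yne
Conditions: Me3SiCHN2, n-BuLi, THF, −78 °C; then 29, −78 → 23 °C
Reagents that add atoms: (trimethylsilyl)diazomethane (C[Si](C)(C)C=[N+]=[N-])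
Why: Colvin rearrangement: the lithiated diazo reagent adds to the aldehyde, Peterson-type elimination gives the alkylidene carbene and 1,2-hydrogen shift gives the terminal alkyne with the E alkene intact.

Step 20
Reactants: 30 (E)-non-3-en-1-yne
Product: 32 (1E,3E)-1-iodo-2-methylnona-1,3-diene, via alkenylalane 31 (not isolated)
Conditions: Me3Al (2 equiv), Cp2ZrCl2 (0.25 equiv), CH2Cl2, 0 → 23 °C; then I2, THF, −30 °C
Reagents that add atoms: trimethylaluminium (C[Al](C)C); iodine (II)
Why: Zirconium-catalysed syn carboalumination of the terminal alkyne puts CH3 on the internal carbon and aluminium on the terminus cis to it, and iodinolysis with retention gives the E,E dienyl iodide.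

Step 21
Reactants: 32 (1E,3E)-1-iodo-2-methylnona-1,3-diene; 33 acrylic acid
Product: 34 (2E,4E,6E)-5-methyldodeca-2,4,6-trienoic acid
Conditions: Pd(OAc)2 (5 mol%), K2CO3, Bu4NCl, DMF, 50 °C; then aq. HCl
Reagents that add atoms: none
Why: Heck reaction: oxidative addition to the alkenyl iodide with retention, syn insertion of the acrylate and syn β-hydride elimination give the 2E acid under ligand-free phase-transfer conditions.

Step 22
Reactants: 28 3β-hydroxy-12-[(4-methoxybenzyl)oxy]eremophil-7(11)E-en-8-one; 34 (2E,4E,6E)-5-methyldodeca-2,4,6-trienoic acid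
Product: 35 12-[(4-methoxybenzyl)oxy]-8-oxoeremophil-7(11)E-en-3α-yl (2E,4E,6E)-5-methyldodeca-2,4,6-trienoate
Conditions: PPh3 (2 equiv), DIAD (2 equiv), 34 (2 equiv), toluene, 0 → 23 °C
Reagents that add atoms: none
Why: Mitsunobu esterification: the axial 3β-alcohol is activated as the alkoxyphosphonium ion and displaced by the carboxylate in an SN2 reaction with inversion, which gives the equatorial 3α ester and relieves the 1,3-diaxial interaction with C14.

Step 23
Reactants: 35 12-[(4-methoxybenzyl)oxy]-8-oxoeremophil-7(11)E-en-3α-yl (2E,4E,6E)-5-methyldodeca-2,4,6-trienoate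
Product: 36 9α-hydroxy-12-[(4-methoxybenzyl)oxy]-8-oxoeremophil-7(11)E-en-3α-yl (2E,4E,6E)-5-methyldodeca-2,4,6-trienoate
Conditions: KN(SiMe3)2 (1.1 equiv), THF, −78 °C; then 2-(phenylsulfonyl)-3-phenyloxaziridine (1.3 equiv), −78 °C; aq. NH4Cl
Reagents that add atoms: 2-(phenylsulfonyl)-3-phenyloxaziridine (O=S(=O)(N1OC1c1ccccc1)c1ccccc1)
Why: Kinetic deprotonation at C9, the only α-CH2 of the enone, gives the cross-conjugated potassium enolate, and oxygen transfer from the N-sulfonyloxaziridine (enolate hydroxylation) should occur on the α face, anti to the axial C14 methyl, to give the equatorial 9α-alcohol.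

Step 24
Reactants: 36 9α-hydroxy-12-[(4-methoxybenzyl)oxy]-8-oxoeremophil-7(11)E-en-3α-yl (2E,4E,6E)-5-methyldodeca-2,4,6-trienoate
Product: 37 CNP0226738.2, 9α,12-dihydroxy-8-oxoeremophil-7(11)E-en-3α-yl (2E,4E,6E)-5-methyldodeca-2,4,6-trienoate
Conditions: DDQ (1.5 equiv), CH2Cl2/pH 7 buffer (10:1), 0 °C
Reagents that add atoms: none
Why: Oxidative cleavage of the 4-methoxybenzyl ether (hydride abstraction, then hydrolysis of the oxocarbenium ion) frees the C12 alcohol without touching the ester, the ketol or the electron-poor alkenes.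

**Compound list**

1 | methyl 4-chloro-3-oxobutanoate | COC(=O)CC(=O)CCl | starting material
2 | 4-methoxybenzyl alcohol | COc1ccc(CO)cc1 | starting material
3 | methyl 4-[(4-methoxybenzyl)oxy]-3-oxobutanoate | COC(=O)CC(=O)COCc1ccc(OC)cc1 | intermediate
4 | 2-(trimethylsilyl)ethanol | C[Si](C)(C)CCO | starting material
5 | 2-(trimethylsilyl)ethyl 4-[(4-methoxybenzyl)oxy]-3-oxobutanoate | C[Si](C)(C)CCOC(=O)CC(=O)COCc1ccc(OC)cc1 | intermediate
6 | ethyl (E)-4-bromo-3-methylbut-2-enoate | CCOC(=O)/C=C(\C)CBr | starting material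
7 | 1-ethyl 6-[2-(trimethylsilyl)ethyl] (2E)-5-{[(4-methoxybenzyl)oxy]acetyl}-3-methylhex-2-enedioate (racemic) | CCOC(=O)/C=C(\C)CC(C(=O)COCc1ccc(OC)cc1)C(=O)OCC[Si](C)(C)C | intermediate
8 | 1-ethyl 6-[2-(trimethylsilyl)ethyl] (2E,5Z)-5-{2-[(4-methoxybenzyl)oxy]-1-(trifluoromethylsulfonyloxy)ethylidene}-3-methylhex-2-enedioate | CCOC(=O)/C=C(\C)C/C(C(=O)OCC[Si](C)(C)C)=C(/OS(=O)(=O)C(F)(F)F)COCc1ccc(OC)cc1 | intermediate
9 | 1-ethyl 6-[2-(trimethylsilyl)ethyl] (2E,5E)-5-{1-[(4-methoxybenzyl)oxy]propan-2-ylidene}-3-methylhex-2-enedioate | CCOC(=O)/C=C(\C)C/C(C(=O)OCC[Si](C)(C)C)=C(/C)COCc1ccc(OC)cc1 | intermediate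
10 | (2E,4E)-6-ethoxy-2-{1-[(4-methoxybenzyl)oxy]propan-2-ylidene}-4-methyl-6-oxohex-4-enoic acid | CCOC(=O)/C=C(\C)C/C(C(=O)O)=C(/C)COCc1ccc(OC)cc1 | intermediate
11 | but-3-en-1-ylmagnesium bromide | C=CCC[Mg]Br | starting material
12 | ethyl (2E,5E)-6-chloro-5-{1-[(4-methoxybenzyl)oxy]propan-2-ylidene}-3-methyl-6-oxohex-2-enoate (acid chloride of 10) | CCOC(=O)/C=C(\C)C/C(C(Cl)=O)=C(/C)COCc1ccc(OC)cc1 | intermediate
13 | ethyl (2E,5E)-5-{1-[(4-methoxybenzyl)oxy]propan-2-ylidene}-3-methyl-6-oxodeca-2,9-dienoate | CCOC(=O)/C=C(\C)C/C(C(=O)CCC=C)=C(/C)COCc1ccc(OC)cc1 | intermediate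
14 | ethyl (2E,5E,6S)-6-hydroxy-5-{1-[(4-methoxybenzyl)oxy]propan-2-ylidene}-3-methyldeca-2,9-dienoate | CCOC(=O)/C=C(\C)C/C([C@@H](O)CCC=C)=C(/C)COCc1ccc(OC)cc1 | intermediate
15 | (E)-but-2-enal | C/C=C/C=O | starting material
16 | ethyl (2E,5E,6S,9E)-6-hydroxy-5-{1-[(4-methoxybenzyl)oxy]propan-2-ylidene}-3-methyl-11-oxoundeca-2,9-dienoate | CCOC(=O)/C=C(\C)C/C([C@@H](O)CC/C=C/C=O)=C(/C)COCc1ccc(OC)cc1 | intermediate
17 | ethyl (2E,5E,6S,9E)-5-{1-[(4-methoxybenzyl)oxy]propan-2-ylidene}-3-methyl-11-oxo-6-[(triethylsilyl)oxy]undeca-2,9-dienoate | CCOC(=O)/C=C(\C)C/C([C@@H](O[Si](CC)(CC)CC)CC/C=C/C=O)=C(/C)COCc1ccc(OC)cc1 | intermediate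
18 | ethyl (2E,5E,6S,8E,10E)-11-[(tert-butyldimethylsilyl)oxy]-5-{1-[(4-methoxybenzyl)oxy]propan-2-ylidene}-3-methyl-6-[(triethylsilyl)oxy]undeca-2,8,10-trienoate | CCOC(=O)/C=C(\C)C/C([C@@H](O[Si](CC)(CC)CC)C/C=C/C=C/O[Si](C)(C)C(C)(C)C)=C(/C)COCc1ccc(OC)cc1 | intermediate
19 | (2E,5E,6S,8E,10E)-11-[(tert-butyldimethylsilyl)oxy]-5-{1-[(4-methoxybenzyl)oxy]propan-2-ylidene}-3-methyl-6-[(triethylsilyl)oxy]undeca-2,8,10-trien-1-ol | OC/C=C(\C)C/C([C@@H](O[Si](CC)(CC)CC)C/C=C/C=C/O[Si](C)(C)C(C)(C)C)=C(/C)COCc1ccc(OC)cc1 | intermediate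
20 | (2E,5E,6S,8E,10E)-11-[(tert-butyldimethylsilyl)oxy]-5-{1-[(4-methoxybenzyl)oxy]propan-2-ylidene}-3-methyl-6-[(triethylsilyl)oxy]undeca-2,8,10-trienal | O=C/C=C(\C)C/C([C@@H](O[Si](CC)(CC)CC)C/C=C/C=C/O[Si](C)(C)C(C)(C)C)=C(/C)COCc1ccc(OC)cc1 | intermediate
21 | 3β-[(tert-butyldimethylsilyl)oxy]-12-[(4-methoxybenzyl)oxy]-8α-[(triethylsilyl)oxy]eremophila-1,7(11)E-dien-15-al (5β-CH3, 10α-H) | CC(C)(C)[Si](C)(C)O[C@H]1C=C[C@H]2C[C@H](O[Si](CC)(CC)CC)/C(=C(\C)COCc3ccc(OC)cc3)C[C@]2(C)[C@H]1C=O | intermediate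
22 | 3β-[(tert-butyldimethylsilyl)oxy]-12-[(4-methoxybenzyl)oxy]-8α-[(triethylsilyl)oxy]eremophila-1,7(11)E-dien-15-ol | CC(C)(C)[Si](C)(C)O[C@H]1C=C[C@H]2C[C@H](O[Si](CC)(CC)CC)/C(=C(\C)COCc3ccc(OC)cc3)C[C@]2(C)[C@H]1CO | intermediate
23 | 3β-[(tert-butyldimethylsilyl)oxy]-12-[(4-methoxybenzyl)oxy]eremophila-1,7(11)E-diene-8α,15-diol | CC(C)(C)[Si](C)(C)O[C@H]1C=C[C@H]2C[C@H](O)/C(=C(\C)COCc3ccc(OC)cc3)C[C@]2(C)[C@H]1CO | intermediate
24 | 15-methanesulfonate of diol 23 | CC(C)(C)[Si](C)(C)O[C@H]1C=C[C@H]2C[C@H](O)/C(=C(\C)COCc3ccc(OC)cc3)C[C@]2(C)[C@H]1COS(C)(=O)=O | intermediate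
25 | 3β-[(tert-butyldimethylsilyl)oxy]-12-[(4-methoxybenzyl)oxy]eremophila-1,7(11)E-dien-8α-ol (4β,5β-dimethyl, 10α-H) | CC(C)(C)[Si](C)(C)O[C@H]1C=C[C@H]2C[C@H](O)/C(=C(\C)COCc3ccc(OC)cc3)C[C@]2(C)[C@H]1C | intermediate
26 | 3β-[(tert-butyldimethylsilyl)oxy]-12-[(4-methoxybenzyl)oxy]eremophil-7(11)E-en-8α-ol | CC(C)(C)[Si](C)(C)O[C@H]1CC[C@H]2C[C@H](O)/C(=C(\C)COCc3ccc(OC)cc3)C[C@]2(C)[C@H]1C | intermediate
27 | 3β-[(tert-butyldimethylsilyl)oxy]-12-[(4-methoxybenzyl)oxy]eremophil-7(11)E-en-8-one | CC(C)(C)[Si](C)(C)O[C@H]1CC[C@H]2CC(=O)/C(=C(\C)COCc3ccc(OC)cc3)C[C@]2(C)[C@H]1C | intermediate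
28 | 3β-hydroxy-12-[(4-methoxybenzyl)oxy]eremophil-7(11)E-en-8-one | O[C@H]1CC[C@H]2CC(=O)/C(=C(\C)COCc3ccc(OC)cc3)C[C@]2(C)[C@H]1C | intermediate
29 | (E)-oct-2-enal | CCCCC/C=C/C=O | starting material
30 | (E)-non-3-en-1-yne | CCCCC/C=C/C#C | intermediate
31 | dimethyl[(1E,3E)-2-methylnona-1,3-dien-1-yl]alane | CCCCC/C=C/C(C)=C/[Al](C)C | intermediate
32 | (1E,3E)-1-iodo-2-methylnona-1,3-diene | CCCCC/C=C/C(C)=C/I | intermediate
33 | acrylic acid | C=CC(=O)O | starting material
34 | (2E,4E,6E)-5-methyldodeca-2,4,6-trienoic acid | CCCCC/C=C/C(C)=C/C=C/C(=O)O | intermediate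
35 | 12-[(4-methoxybenzyl)oxy]-8-oxoeremophil-7(11)E-en-3α-yl (2E,4E,6E)-5-methyldodeca-2,4,6-trienoate | CCCCC/C=C/C(C)=C/C=C/C(=O)O[C@@H]1CC[C@H]2CC(=O)/C(=C(\C)COCc3ccc(OC)cc3)C[C@]2(C)[C@H]1C | intermediate
36 | 9α-hydroxy-12-[(4-methoxybenzyl)oxy]-8-oxoeremophil-7(11)E-en-3α-yl (2E,4E,6E)-5-methyldodeca-2,4,6-trienoate | CCCCC/C=C/C(C)=C/C=C/C(=O)O[C@@H]1CC[C@H]2[C@H](O)C(=O)/C(=C(\C)COCc3ccc(OC)cc3)C[C@]2(C)[C@H]1C | intermediate
37 | CNP0226738.2, 9α,12-dihydroxy-8-oxoeremophil-7(11)E-en-3α-yl (2E,4E,6E)-5-methyldodeca-2,4,6-trienoate (4β,5β-dimethyl, 10α-H) | CCCCC/C=C/C(C)=C/C=C/C(=O)O[C@@H]1CC[C@H]2[C@H](O)C(=O)/C(=C(\C)CO)C[C@]2(C)[C@H]1C | target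

**Step count**

Total: 24 steps. Longest linear sequence: 21 steps (steps 1–18, then 22–24); the acid 34 is made in 3 steps (19–21).

**Steps most likely to fail**

Step 13. The Lewis acid may strip the silyl dienol ether or divert the reaction into a stepwise Mukaiyama–Michael path, which would cost material and loosen control of the C3/C4 relationship and of the ring fusion. The fallback sets out from ester 18 and uses neither the aldehyde nor a Lewis acid. Thermal intramolecular Diels–Alder reaction of 18 itself (toluene, BHT, 150 °C, sealed tube), with the C15 ethyl ester as activating group, should give the ethyl ester adduct F1. Reduction of F1 with i-Bu2AlH (CH2Cl2, −78 °C) gives the triethylsilyl ether alcohol 22, which is isolated and comes back to the route at the PPTS stage of step 14.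

Step 22. Formation of the alkoxyphosphonium ion at the axial, 1,3-diaxially hindered alcohol may be slow, and anti-periplanar E2 elimination towards C2 or C4 may outrun substitution by the weakly acidic trienoic acid. The fallback sets out from 28 and separates inversion from acylation. Mitsunobu inversion with the stronger and smaller 4-nitrobenzoic acid (PPh3, DIAD, toluene) should give the 3α 4-nitrobenzoate F2. Methanolysis (K2CO3, MeOH, 0 °C) gives the equatorial 3α-alcohol F3. Yamaguchi esterification of F3 with acid 34 (2,4,6-trichlorobenzoyl chloride, Et3N, THF; then DMAP, toluene) proceeds with retention and comes back to the route at 35.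

Step 23. The amide base may also deprotonate the trienoate (at its C5 methyl group) or the γ positions of the enone, and the enolate may add to the sulfonimine by-product, so chemoselectivity rather than facial selectivity is at risk. The fallback sets out from 35 and avoids a strong base. Soft enolisation (Me3SiOTf, Et3N, CH2Cl2, −78 → 0 °C) should give the trimethylsilyl enol ether F4. Rubottom oxidation with dimethyldioxirane (acetone/CH2Cl2, −78 °C; then citric acid, aq. THF) should epoxidise the electron-rich enol ether on the α face far faster than the ester-conjugated triene, and comes back to the route at 36.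

**Further compounds**

F1 | step 13 | ethyl 3β-[(tert-butyldimethylsilyl)oxy]-12-[(4-methoxybenzyl)oxy]-8α-[(triethylsilyl)oxy]eremophila-1,7(11)E-dien-15-oate | CC(C)(C)[Si](C)(C)O[C@H]1C=C[C@H]2C[C@H](O[Si](CC)(CC)CC)/C(=C(\C)COCc3ccc(OC)cc3)C[C@]2(C)[C@H]1C(=O)OCC
F2 | step 22 | 12-[(4-methoxybenzyl)oxy]-8-oxoeremophil-7(11)E-en-3α-yl 4-nitrobenzoate | O=C(O[C@@H]1CC[C@H]2CC(=O)/C(=C(\C)COCc3ccc(OC)cc3)C[C@]2(C)[C@H]1C)c1ccc([N+](=O)[O-])cc1
F3 | step 22 | 3α-hydroxy-12-[(4-methoxybenzyl)oxy]eremophil-7(11)E-en-8-one | O[C@@H]1CC[C@H]2CC(=O)/C(=C(\C)COCc3ccc(OC)cc3)C[C@]2(C)[C@H]1C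
F4 | step 23 | 12-[(4-methoxybenzyl)oxy]-8-[(trimethylsilyl)oxy]eremophila-7(11)E,8-dien-3α-yl (2E,4E,6E)-5-methyldodeca-2,4,6-trienoate | CCCCC/C=C/C(C)=C/C=C/C(=O)O[C@@H]1CC[C@H]2C=C(O[Si](C)(C)C)/C(=C(\C)COCc3ccc(OC)cc3)C[C@]2(C)[C@H]1C
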